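**Plan**

- Numbering: chromone A is the 7-hydroxychromone unit (unprimed atoms) and chromone B the 8-hydroxychromone unit (primed atoms); they are joined C6–C5'.
- Enabling feature: the benzene ring of chromone B has four adjacent substituted carbons, C5' (aryl), C4a' (bearing acyl carbon C4'), C8a' (bearing O1') and C8' (hydroxyl). This is the pattern of a 6-aryl-3-alkoxysalicylate.
- Cuts: first O1'–C2' and C3'–C4' (pyranone of chromone B, back to a salicylic ester and 4-phenylbut-1-yne). Then C7'–C8' and C4a'–C5' (benzene ring of chromone B, back to a 4-methoxy bis-silyl diene and a 3-oxo acetal grown from a C6 acetyl group on chromone A). Last O1–C2 and C2–C3 of chromone A.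
- Forward order: pyranone of chromone A on 4,6-diacetylresorcinol, one-carbon extension of the second acetyl group, benzene ring of chromone B by (3+3) benzannulation, pyranone of chromone B, then cleavage of both methyl ethers.
- Stereochemistry: the target has no stereocentre, so none has to be set; the two transient stereocentres of the benzannulation vanish on aromatization.

Key step: step 8

Remark: the C6–C5' axis carries no descriptor in the target and is treated as unassigned; silyl enol ether 9 and diene 10 are used as the double-bond isomer mixtures obtained, since their geometry is lost in step 8.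

**Route**

Step 1
Reactants: 1 4,6-diacetylresorcinol; 2 ethyl 3-phenylpropanoate
Product: 3 1-(5-acetyl-2,4-dihydroxyphenyl)-5-phenylpentane-1,3-dione
Conditions: LiN(SiMe3)2 (3.05 equiv), THF, −78 → 0 °C; then 2 (1.0 equiv), 0 °C → rt; aq. HCl
Reagents that add atoms: none
Why: Claisen condensation in which three equivalents of base give the bis-phenoxide mono-enolate of 1, which should acylate once with the limiting ester; the ethoxide released deprotonates the new β-diketone, so no base is left to enolize the second acetyl group.

Step 2
Reactants: 3 1-(5-acetyl-2,4-dihydroxyphenyl)-5-phenylpentane-1,3-dione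
Product: 4 6-acetyl-7-hydroxy-2-(2-phenylethyl)chromen-4-one
Conditions: H2SO4 (cat.), AcOH, 100 °C
Reagents that add atoms: none
Why: Acid-catalysed cyclodehydration of an o-hydroxyaryl 1,3-diketone to the 4-pyranone; only the hydroxyl ortho to the diketone chain can reach its distal carbonyl, the other being para to the chain.

Step 3
Reactants: 4 6-acetyl-7-hydroxy-2-(2-phenylethyl)chromen-4-one
Product: 5 6-acetyl-7-methoxy-2-(2-phenylethyl)chromen-4-one
Conditions: MeI, K2CO3, acetone, reflux
Reagents that add atoms: iodomethane CI
Why: Williamson O-methylation of the only acidic site, the chelated 7-hydroxyl; K2CO3 is too weak to enolize the acetyl group or the side-chain methylene.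

Step 4
Reactants: 5 6-acetyl-7-methoxy-2-(2-phenylethyl)chromen-4-one
Product: 6 6-[(2E)-3-(dimethylamino)prop-2-enoyl]-7-methoxy-2-(2-phenylethyl)chromen-4-one
Conditions: Me2NCH(OMe)2 (1.5 equiv), toluene, 100 °C
Reagents that add atoms: N,N-dimethylformamide dimethyl acetal COC(OC)N(C)C
Why: Condensation of an aryl methyl ketone with the amide acetal to the E-enaminone under neutral conditions; the unhindered acetyl methyl should react ahead of the more crowded, vinylogously activated methylene at C2 of the chromone.

Step 5
Reactants: 6 6-[(2E)-3-(dimethylamino)prop-2-enoyl]-7-methoxy-2-(2-phenylethyl)chromen-4-one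
Product: 7 6-(3,3-dimethoxypropanoyl)-7-methoxy-2-(2-phenylethyl)chromen-4-one
Conditions: HCl (3 equiv, anhydrous), MeOH, 0 °C → rt
Reagents that add atoms: methanol CO
Why: Acid-mediated alcoholysis of the vinylogous amide (C-protonation, addition of methanol to the iminium ion, loss of dimethylamine as its salt, second addition of methanol) should give the 3-oxo acetal; the chromone is inert to anhydrous acid.

Step 6
Reactants: 8 methyl 4-methoxy-3-oxobutanoate
Product: 9 methyl 4-methoxy-3-(trimethylsilyloxy)but-2-enoate
Conditions: Me3SiCl, Et3N, toluene, rt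
Reagents that add atoms: chlorotrimethylsilane C[Si](C)(C)Cl
Why: Soft enolization and O-silylation of the β-keto ester gives the silyl enol ether conjugated with the ester.

Step 7
Reactants: 9 methyl 4-methoxy-3-(trimethylsilyloxy)but-2-enoate
Product: 10 1,4-dimethoxy-1,3-bis(trimethylsilyloxy)buta-1,3-diene
Conditions: LiN(iPr)2, THF, −78 °C; then Me3SiCl, −78 °C → rt
Reagents that add atoms: chlorotrimethylsilane C[Si](C)(C)Cl
Why: γ-Deprotonation of the vinylogous ester at the methoxymethylene carbon and O-silylation of the dienolate gives the 1,3-bis(silyloxy)diene, the standard two-stage preparation of such dienes from β-keto esters.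

Step 8
Reactants: 7 6-(3,3-dimethoxypropanoyl)-7-methoxy-2-(2-phenylethyl)chromen-4-one; 10 1,4-dimethoxy-1,3-bis(trimethylsilyloxy)buta-1,3-diene
Product: 12 methyl 2-hydroxy-3-methoxy-6-[7-methoxy-4-oxo-2-(2-phenylethyl)chromen-6-yl]benzoate, via open-chain keto ester 11 (not isolated)
Conditions: 10 (2 equiv), TiCl4 (2.2 equiv), CH2Cl2, −78 → 20 °C; then H2O
Reagents that add atoms: none
Why: TiCl4 ionizes the dimethyl acetal of 7 to an oxocarbenium ion, and the methoxy-bearing terminal carbon of diene 10 adds to it in a vinylogous Mukaiyama reaction (bond C7'–C8'), giving 11 as its titanium enolate. The central carbon of that enolate then closes the six-membered carbocycle on the aryl ketone carbon by a 6-(enolendo)-exo-trig aldol addition (bond C4a'–C5'), and loss of water and methanol aromatizes the ring to the salicylate. The closest known reaction type is the formal (3+3) cyclocondensation of 1,3-bis(silyloxy)-1,3-dienes with 3-oxo acetals or 3-silyloxy enones to give salicylates. No stereocentre remains, since the two of 11 vanish on aromatization and the geometry of 10 is irrelevant. The step needs regioselectivity (terminal carbon to the acetal carbon, central carbon to the ketone carbon), which is secured because the oxocarbenium ion is the most electrophilic and least hindered site and the terminal carbon the most nucleophilic one, leaving the hindered ketone for the intramolecular step. It also needs chemoselectivity against chromone A, whose C4 carbonyl is a vinylogous ester and whose C2 is fully substituted, so neither should compete with the oxocarbenium ion; the second equivalent of TiCl4 allows for coordination to that carbonyl.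

Step 9
Reactants: 12 methyl 2-hydroxy-3-methoxy-6-[7-methoxy-4-oxo-2-(2-phenylethyl)chromen-6-yl]benzoate
Product: 13 2-hydroxy-N,3-dimethoxy-N-methyl-6-[7-methoxy-4-oxo-2-(2-phenylethyl)chromen-6-yl]benzamide
Conditions: MeNHOMe·HCl (6 equiv), AlMe3 (5 equiv), CH2Cl2, 0 °C → reflux; aq. HCl
Reagents that add atoms: N,O-dimethylhydroxylamine hydrochloride CNOC.Cl
Why: Aluminium-amide aminolysis of the ester (Weinreb amidation); the aluminium phenoxide formed at the ortho hydroxyl chelates and activates the crowded ester carbonyl, and the amine salt is kept in excess so that no free AlMe3 is left to attack chromone A.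

Step 10
Reactants: 13 2-hydroxy-N,3-dimethoxy-N-methyl-6-[7-methoxy-4-oxo-2-(2-phenylethyl)chromen-6-yl]benzamide; 14 4-phenylbut-1-yne
Product: 15 6-[3-hydroxy-4-methoxy-2-(5-phenylpent-2-ynoyl)phenyl]-7-methoxy-2-(2-phenylethyl)chromen-4-one
Conditions: 14 (5 equiv), n-BuLi (4.8 equiv), THF, −78 °C; then 13, −78 → 0 °C; cold dilute aq. HCl
Reagents that add atoms: none
Why: Weinreb ketone synthesis, in which chelation holds the addition of the lithium acetylide at the ketone stage so that no tertiary alcohol forms; the excess acetylide covers the phenol proton, and the vinylogous-ester carbonyl of chromone A is far less electrophilic than the amide.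

Step 11
Reactants: 15 6-[3-hydroxy-4-methoxy-2-(5-phenylpent-2-ynoyl)phenyl]-7-methoxy-2-(2-phenylethyl)chromen-4-one
Product: 17 8-methoxy-5-[7-methoxy-4-oxo-2-(2-phenylethyl)chromen-6-yl]-2-(2-phenylethyl)chromen-4-one, via diethylamino enone 16 (not isolated)
Conditions: Et2NH, EtOH, reflux
Reagents that add atoms: none
Why: Conjugate addition of the secondary amine to the ynone gives amino enone 16, which the ortho phenol attacks in an addition–elimination that releases the amine; the overall 6-endo closure gives the 4-pyranone and not the 5-exo benzofuranone.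

Step 12
Reactants: 17 8-methoxy-5-[7-methoxy-4-oxo-2-(2-phenylethyl)chromen-6-yl]-2-(2-phenylethyl)chromen-4-one
Product: 18 8-hydroxy-5-[7-hydroxy-4-oxo-2-(2-phenylethyl)chromen-6-yl]-2-(2-phenylethyl)chromen-4-one (the target)
Conditions: BBr3 (8 equiv), CH2Cl2, −78 °C → rt; then H2O
Reagents that add atoms: none
Why: Lewis-acid cleavage of both aryl methyl ethers by BBr3 (bromide attack on the methyl of the boron-complexed ether); the excess allows for complexation at the two pyranone carbonyls, and the pyranones and phenylethyl chains are inert.

**Compound list**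

1 | 4,6-diacetylresorcinol | CC(=O)c1cc(C(C)=O)c(O)cc1O | starting material
2 | ethyl 3-phenylpropanoate | CCOC(=O)CCc1ccccc1 | starting material
3 | 1-(5-acetyl-2,4-dihydroxyphenyl)-5-phenylpentane-1,3-dione | CC(=O)c1cc(C(=O)CC(=O)CCc2ccccc2)c(O)cc1O | intermediate
4 | 6-acetyl-7-hydroxy-2-(2-phenylethyl)chromen-4-one | CC(=O)c1cc2c(=O)cc(CCc3ccccc3)oc2cc1O | intermediate
5 | 6-acetyl-7-methoxy-2-(2-phenylethyl)chromen-4-one | CC(=O)c1cc2c(=O)cc(CCc3ccccc3)oc2cc1OC | intermediate
6 | 6-[(2E)-3-(dimethylamino)prop-2-enoyl]-7-methoxy-2-(2-phenylethyl)chromen-4-one | CN(C)/C=C/C(=O)c1cc2c(=O)cc(CCc3ccccc3)oc2cc1OC | intermediate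
7 | 6-(3,3-dimethoxypropanoyl)-7-methoxy-2-(2-phenylethyl)chromen-4-one | COC(OC)CC(=O)c1cc2c(=O)cc(CCc3ccccc3)oc2cc1OC | intermediate
8 | methyl 4-methoxy-3-oxobutanoate (methyl 4-methoxyacetoacetate) | COCC(=O)CC(=O)OC | starting material
9 | methyl 4-methoxy-3-(trimethylsilyloxy)but-2-enoate (double-bond isomer mixture) | COCC(O[Si](C)(C)C)=CC(=O)OC | intermediate
10 | 1,4-dimethoxy-1,3-bis(trimethylsilyloxy)buta-1,3-diene (double-bond isomer mixture) | COC=C(O[Si](C)(C)C)C=C(OC)O[Si](C)(C)C | intermediate
11 | methyl 4,5-dimethoxy-7-[7-methoxy-4-oxo-2-(2-phenylethyl)chromen-6-yl]-3,7-dioxoheptanoate (diastereomer mixture, present as its titanium enolate, not isolated) | COC(=O)CC(=O)C(OC)C(OC)CC(=O)c1cc2c(=O)cc(CCc3ccccc3)oc2cc1OC | intermediate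
12 | methyl 2-hydroxy-3-methoxy-6-[7-methoxy-4-oxo-2-(2-phenylethyl)chromen-6-yl]benzoate | COC(=O)c1c(O)c(OC)ccc1-c1cc2c(=O)cc(CCc3ccccc3)oc2cc1OC | intermediate
13 | 2-hydroxy-N,3-dimethoxy-N-methyl-6-[7-methoxy-4-oxo-2-(2-phenylethyl)chromen-6-yl]benzamide | CON(C)C(=O)c1c(O)c(OC)ccc1-c1cc2c(=O)cc(CCc3ccccc3)oc2cc1OC | intermediate
14 | 4-phenylbut-1-yne | C#CCCc1ccccc1 | starting material
15 | 6-[3-hydroxy-4-methoxy-2-(5-phenylpent-2-ynoyl)phenyl]-7-methoxy-2-(2-phenylethyl)chromen-4-one | COc1ccc(-c2cc3c(=O)cc(CCc4ccccc4)oc3cc2OC)c(C(=O)C#CCCc2ccccc2)c1O | intermediate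
16 | 6-{2-[3-(diethylamino)-5-phenylpent-2-enoyl]-3-hydroxy-4-methoxyphenyl}-7-methoxy-2-(2-phenylethyl)chromen-4-one (either double-bond geometry, not isolated) | CCN(CC)C(CCc1ccccc1)=CC(=O)c1c(O)c(OC)ccc1-c1cc2c(=O)cc(CCc3ccccc3)oc2cc1OC | intermediate
17 | 8-methoxy-5-[7-methoxy-4-oxo-2-(2-phenylethyl)chromen-6-yl]-2-(2-phenylethyl)chromen-4-one | COc1ccc(-c2cc3c(=O)cc(CCc4ccccc4)oc3cc2OC)c2c(=O)cc(CCc3ccccc3)oc12 | intermediate
18 | 8-hydroxy-5-[7-hydroxy-4-oxo-2-(2-phenylethyl)chromen-6-yl]-2-(2-phenylethyl)chromen-4-one (CNP0279305.0) | O=c1cc(CCc2ccccc2)oc2cc(O)c(-c3ccc(O)c4oc(CCc5ccccc5)cc(=O)c34)cc12 | target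

**Step count**

Total: 12 steps. Longest linear sequence: 10 steps (steps 1–5 and 8–12 from 1); the diene branch (steps 6–7) joins at step 8.

**Steps most likely to fail**

Step 8 (benzannulation). The Lewis-basic pyranone carbonyl of 7 may sequester TiCl4 so that the acetal is not ionized, or the titanium enolate may fail to add to the hindered ortho-methoxyaryl ketone, leaving open-chain material. The fallback separates the two bond formations and makes no compound outside the list (F0). Setting out from 7 and 10, catalytic Me3SiOTf in CH2Cl2 at −78 °C should effect only the vinylogous Mukaiyama addition to the acetal, and the open-chain keto ester 11 is isolated after aqueous work-up. The ring is then closed as an intramolecular Knoevenagel condensation of the β-keto ester methylene with the aryl ketone (piperidinium acetate, toluene, azeotropic removal of water), and β-elimination of methanol aromatizes the ring. The route is rejoined at 12.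

Step 9 (ester to N-methoxy-N-methylamide). Attack of the aluminium amide at a carbonyl carbon flanked by the hydroxyl and the twisted aryl group may stall, and prolonged heating may let the reagent open the pyranone of chromone A instead. The fallback sets out from 12 and cleaves the ester at its methyl carbon, not at its carbonyl carbon (LiI, pyridine, reflux; SN2 dealkylation, indifferent to the crowding). This should give 2-hydroxy-3-methoxy-6-[7-methoxy-4-oxo-2-(2-phenylethyl)chromen-6-yl]benzoic acid F1. The acid is then coupled with MeNHOMe·HCl by means of 1,1'-carbonyldiimidazole in THF, which returns to the route at 13.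

Step 10 (acetylide addition). The acetylide may be used up by deprotonation of the side-chain methylene at C2 of chromone A, or it may add irreversibly to the C4 carbonyl of chromone A faster than to the hindered, phenoxide-deactivated amide. The fallback sets out from 13 and uses the kinetic lithium enolate of 4-phenylbutan-2-one (LiN(iPr)2, THF, −78 °C, then 13, → rt). Its aldol-type additions to chromone A are reversible, whereas C-acylation by the amide is not. This should give 1-{2-hydroxy-3-methoxy-6-[7-methoxy-4-oxo-2-(2-phenylethyl)chromen-6-yl]phenyl}-5-phenylpentane-1,3-dione F2. Acid-catalysed cyclodehydration (H2SO4 cat., AcOH, 100 °C) then gives the pyranone of chromone B directly, rejoining the route at 17 and bypassing 15 and 16.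

**Further compounds**

F0 | step 8 | none | none
F1 | step 9 | 2-hydroxy-3-methoxy-6-[7-methoxy-4-oxo-2-(2-phenylethyl)chromen-6-yl]benzoic acid | COc1ccc(-c2cc3c(=O)cc(CCc4ccccc4)oc3cc2OC)c(C(=O)O)c1O
F2 | step 10 | 1-{2-hydroxy-3-methoxy-6-[7-methoxy-4-oxo-2-(2-phenylethyl)chromen-6-yl]phenyl}-5-phenylpentane-1,3-dione | COc1ccc(-c2cc3c(=O)cc(CCc4ccccc4)oc3cc2OC)c(C(=O)CC(=O)CCc2ccccc2)c1O
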